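## The problem

The target **22**, 7-hydroxy-6-methoxy-3-[(6-methoxy-2-oxo-2H-chromen-7-yl)oxy]-2H-chromen-2-one, consists of two scopoletin-type coumarins. Unit A carries the free 7-hydroxyl and the 6-methoxy group; unit B is a scopoletin (**7**) whose C7' oxygen is bonded to C3 of unit A. There is no stereocentre, so the task is connectivity and site selectivity only.

The ether carbon C3 is an sp2 carbon next to the lactone carbonyl and is not activated for substitution by a phenoxide (conjugate addition goes to C4). The C3–O bond is therefore best made while C3 is still a saturated CH2.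

The oxygens at C6 and C7 of unit A differ by one methyl group. The only intrinsic handle is the higher acidity of the 7-OH, which is conjugated through C4a, C4 and C3 with the C2 carbonyl.

Both lactones open with hydroxide, alkoxide or amines on heating, and the unsubstituted C3'–C4' double bond of unit B accepts nucleophiles and hydrogen. Strong bases must therefore be used cold and briefly, and hydrogenolysis is avoided.

The enabling feature lies in pyranone A. O1 and C4 sit on the neighbouring arene carbons C8a and C4a, C4 is a CH at the formyl oxidation level, C5 and C8 are unsubstituted, and C6 and C7 both bear oxygen. A symmetric 6,7-dioxygenated aryne across C4a–C8a can therefore take O1 and C4 from one molecule of DMF (**10**), and C2–C3 with its aryloxy group is the acetate unit of an O-alkylated scopoletin.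

## Retrosynthesis

**22 back to 18 (ring A oxygens).** The O–CH3 bond at C6 and the O–H at C7 are installed last: **22** comes from the para-methoxybenzyl ether **21**, **21** from phenol **20** by O-methylation, **20** from catechol **19** by alkylation of the more acidic 7-OH, and **19** from the methylenedioxy compound **18**. The reason is the aryne. An aryne that already carried OMe and OR would be unsymmetrical, with both substituents remote from the triple bond, and would give both regioisomers. A symmetric acetal gives one product, and the acetal is the one catechol mask that a boron Lewis acid opens while leaving the methyl ether of unit B alone; a 6,7-dimethoxy analogue would require picking one of three methyl ethers. The para-methoxybenzyl group is chosen because acid removes it without touching the two pyranone double bonds. The forward steps must deliver chemoselective acetal cleavage and site-selective mono-alkylation.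

**18 back to 6, 10 and 9 (pyranone A).** Four bonds are cut: O1–C8a, C4–C4a, C3–C4 and O1–C2. This leaves aryne precursor **6**, DMF **10** and aryloxyacetate **9**. Cutting the C3–O ether instead would require substitution at an unactivated sp2 carbon. Cutting only C3–C4 and O1–C2 (the classical condensation) needs an ortho-hydroxy aldehyde and hot anhydride; it is kept as the fallback. The aryne cut is convergent, runs near room temperature, and forms every bond around O1 and C4 in one flask from three small components. The forward reaction must have DMF capture the aryne before the enolate does, and needs an enolate of **9** that is reactive enough for the quinone methide yet tame toward the pyranone of unit B. A preformed zinc enolate (**12**) is therefore used.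

**9 back to 7 and 8.** The O–CH2 bond is cut, giving scopoletin **7** and ethyl bromoacetate **8**. This makes the troublesome ether as an ordinary phenol alkylation at sp3 carbon and needs only a carbonate base.

**6 back to 2 and 1.** The C–Si and O–S bonds are cut, leading to 6-bromosesamol **2** and then sesamol **1** by removal of bromine. The ortho-silyl triflate arises in one pot through silyl ether **3**, aryllithium **4** and lithium phenoxide **5**; the position para to a dioxole oxygen and ortho to the hydroxyl directs the bromination.

## Roads not taken

**Alternative 1:** Both pyranone double bonds (C3–C4 and C3'–C4') are cut. Tetraene **A2**, a bis(aryl ester) with two styrene units, one acrylate and one 2-aryloxyacrylate, would be closed twice by the second-generation Grubbs catalyst (H2IMes)(PCy3)Cl2Ru(CHPh) to the 7-O-silyl target **A1**.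
- Merits: neutral conditions and both rings in one operation. The 6-OMe and 7-OSi groups are different from the start, so only a desilylation follows. That is clearly better than the four-step endgame of the chosen plan.
- Weak points: the closure on unit A must form a trisubstituted, oxygen-bearing double bond from a 1,1-disubstituted captodative olefin, a slow substrate class, while unit B closes easily; partial conversion is likely. Four terminal olefins allow pairings other than the two wanted. **A2** contains two aryl acrylates, which are acylating agents prone to hydrolysis and polymerisation. Its central 2-aryloxyacrylate and both vinylphenols each need their own synthesis.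
- Comparison: the chosen plan buys both halves as phenols and reaches the key step in three steps, with no competing olefin pairings. Against the shorter endgame of this alternative it sets much cheaper fragment assembly.

**Alternative 2:** The benzene ring of unit A is built (C5–C6, C4a–C8a and C8–C8a). Heating the chromium carbene complex **A4**, (CO)5Cr=C(OMe)C(OtBu)=CH2, with terminal alkyne **A5**, followed by air oxidation, would give phenol **A3** (racemic).
- Merits: the methoxy group (from the carbene carbon) and the tert-butoxy group (from the vinyl unit) are differentiated by construction, and the phenol lands next to the side chain by the usual regiochemistry of terminal alkynes. In regiochemical certainty this is better than the chosen plan, which differentiates a catechol by acidity.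
- Weak points: stoichiometric chromium, a sensitive alkoxyvinyl carbene complex, and the construction of an arene that can be bought oxygenated. **A3** is at the dihydrocinnamate level and would still need lactonisation, dehydrogenation at C3–C4 and removal of the tert-butyl group.
- Comparison: the step count after the key step is similar, but the route to **A4** and **A5** is far longer than the route to **6** and **9**. The chosen plan sets arene rings from commerce against the better regiocontrol of this alternative.

**Alternative 3:** The O1'–C8a' bond of unit B is cut. Indanone **A7** would undergo Baeyer–Villiger oxidation with a peracid; the electron-rich aryl carbon (para to methoxy) migrates and gives dihydrocoumarin **A6**.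
- Merits: every step is a known reaction type, the migration preference is reliable, and unit A carries OAc and OMe already differentiated. In precedent this is stronger than the chosen key step.
- Weak points: unit B is rebuilt from an indanone although scopoletin **7** is commercial. **A6** leaves C3'–C4' saturated, so a late dehydrogenation and a deacetylation remain. The peracid may also attack the enol-ether double bond C3–C4 of unit A. The C3–O ether problem is not solved by this cut and must be handled earlier.
- Comparison: the chosen plan is shorter and more convergent. Against the better precedent of this alternative it sets a fallback of known chemistry that rejoins the route at **18**.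

Key step: step 4

Remark on the chemistry: metal enolates **11** and **12** are drawn as O-bound monomers, and **16** and **17** are racemic diastereomer mixtures whose two stereocentres disappear within the same step.

## Route

Step 1
Reactants: 1 sesamol (1,3-benzodioxol-5-ol)
Product: 2 6-bromo-1,3-benzodioxol-5-ol
Conditions: NBS, CH2Cl2, −20 → 0 °C
Reagents that add atoms: N-bromosuccinimide, O=C1CCC(=O)N1Br
Why: Electrophilic aromatic bromination; C6 is ortho to the hydroxyl and para to a dioxole oxygen, while C4 between two oxygens is hindered, so monobromination at C6 is expected.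

Step 2
Reactants: 2 6-bromo-1,3-benzodioxol-5-ol
Product: 6 6-(trimethylsilyl)-1,3-benzodioxol-5-yl trifluoromethanesulfonate, via aryl trimethylsilyl ether 3 (not isolated), via aryllithium 4 (not isolated), via lithium 2-silylphenoxide 5 (not isolated)
Conditions: HMDS, THF, reflux; evaporate; n-BuLi, THF, −100 → −80 °C; Tf2O, −100 °C → rt
Reagents that add atoms: hexamethyldisilazane, C[Si](C)(C)N[Si](C)(C)C; trifluoromethanesulfonic anhydride, O=S(=O)(OS(=O)(=O)C(F)(F)F)C(F)(F)F
Why: Standard one-pot route to ortho-silylaryl triflates from ortho-bromophenols: O-silylation, bromine–lithium exchange, anionic 1,3 O→C silyl shift (retro-Brook rearrangement) and O-triflation of the phenoxide.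

Step 3
Reactants: 7 scopoletin (7-hydroxy-6-methoxy-2H-chromen-2-one); 8 ethyl bromoacetate
Product: 9 ethyl 2-[(6-methoxy-2-oxo-2H-chromen-7-yl)oxy]acetate
Conditions: K2CO3, acetone, reflux
Reagents that add atoms: none
Why: Williamson ether synthesis of an acidic 7-hydroxycoumarin with a reactive α-halo ester; anhydrous carbonate leaves the lactone intact.

Step 4
Reactants: 9 ethyl 2-[(6-methoxy-2-oxo-2H-chromen-7-yl)oxy]acetate; 6 6-(trimethylsilyl)-1,3-benzodioxol-5-yl trifluoromethanesulfonate; 10 N,N-dimethylformamide
Product: 18 3-[(6-methoxy-2-oxo-2H-chromen-7-yl)oxy]-6,7-methylenedioxycoumarin, via lithium enolate 11 (not isolated), via chlorozinc enolate 12 (not isolated), via 4,5-methylenedioxybenzyne 13 (not isolated), via aminobenzoxete 14 (not isolated), via ortho-quinone methide 15 (not isolated), via zinc phenoxide adduct 16 (not isolated), via 4-(dimethylamino)chroman-2-one 17 (not isolated)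
Conditions: 9, LiN(SiMe3)2, THF, −78 °C; ZnCl2, −78 → 0 °C; transfer into CsF, DMF (10, solvent), rt; 6 by syringe pump, rt → 50 °C
Reagents that add atoms: none
Why: Proposed new method: fluoride removes the silyl group of 6 and triflate leaves to give aryne 13; the carbonyl oxygen of solvent DMF adds to 13 and the aryl anion closes on the iminium carbon to benzoxete 14 (O1–C8a and C4–C4a), which opens to ortho-quinone methide 15. Zinc enolate 12, made beforehand from 9 through lithium enolate 11, adds through its α-carbon to the aminomethylene carbon of 15 in a Mannich-type step that restores the arene (C3–C4) and gives phenoxide 16. Phenoxide 16 lactonises by 6-exo-trig acyl substitution with loss of ethoxide (O1–C2) to 17, and E1cB loss of dimethylamine, driven by conjugation of the new C3–C4 double bond with lactone and arene, gives 18. The closest known reaction type is the three-component coupling of ortho-silylaryl triflates, DMF and active methylene compounds (malonates, β-keto esters) to coumarins and 2H-chromenes; a singly activated α-aryloxy ester enolate has not been shown as the third component, which is why it is preformed and not left to fluoride as base. Pyranone A is closed in a formal [4+2] sense from the O1–C8a–C4a–C4 unit of 15 and the C3–C2 unit of 12, the ring-closing bond being O1–C2. No stereocentre remains, since C3 and C4 of 16 and 17 form without control and are both erased by the elimination. The step needs chemoselectivity and no regioselectivity: 13 is symmetric, DMF as solvent should outcompete the dilute, weakly nucleophilic zinc enolate for the aryne when 6 is added slowly, and the zinc counter-ion should hold the enolate back from Claisen self-condensation and from conjugate addition to the pyranone of unit B.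

Step 5
Reactants: 18 3-[(6-methoxy-2-oxo-2H-chromen-7-yl)oxy]-6,7-methylenedioxycoumarin
Product: 19 6,7-dihydroxy-3-[(6-methoxy-2-oxo-2H-chromen-7-yl)oxy]-2H-chromen-2-one
Conditions: BCl3, CH2Cl2, 0 °C → rt; then H2O
Reagents that add atoms: none
Why: Lewis-acid cleavage of an aryl methylenedioxy acetal; BCl3 opens the strained, doubly activated O–CH2–O unit much faster than unchelated aryl methyl ethers, so the C6' methoxy group and the diaryl-type ether should survive.

Step 6
Reactants: 19 6,7-dihydroxy-3-[(6-methoxy-2-oxo-2H-chromen-7-yl)oxy]-2H-chromen-2-one
Product: 20 6-hydroxy-7-[(4-methoxybenzyl)oxy]-3-[(6-methoxy-2-oxo-2H-chromen-7-yl)oxy]-2H-chromen-2-one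
Conditions: 4-methoxybenzyl chloride (1.05 equiv), NaHCO3, NaI (cat.), DMF, 40 °C
Reagents that add atoms: 4-methoxybenzyl chloride, COc1ccc(CCl)cc1
Why: Site-selective Williamson alkylation; hydrogencarbonate ionises only the 7-OH, whose phenoxide is conjugated with the C2 carbonyl, as in the para-selective mono-alkylation of carbonyl-conjugated catechols and the 7-selective alkylation of 6,7-dihydroxycoumarins.

Step 7
Reactants: 20 6-hydroxy-7-[(4-methoxybenzyl)oxy]-3-[(6-methoxy-2-oxo-2H-chromen-7-yl)oxy]-2H-chromen-2-one
Product: 21 6-methoxy-7-[(4-methoxybenzyl)oxy]-3-[(6-methoxy-2-oxo-2H-chromen-7-yl)oxy]-2H-chromen-2-one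
Conditions: MeI, K2CO3, DMF, rt
Reagents that add atoms: iodomethane, CI
Why: Williamson O-methylation of the one remaining phenol; anhydrous carbonate at room temperature leaves lactones and the benzylic ether untouched.

Step 8
Reactants: 21 6-methoxy-7-[(4-methoxybenzyl)oxy]-3-[(6-methoxy-2-oxo-2H-chromen-7-yl)oxy]-2H-chromen-2-one
Product: 22 7-hydroxy-6-methoxy-3-[(6-methoxy-2-oxo-2H-chromen-7-yl)oxy]-2H-chromen-2-one
Conditions: TFA, pentamethylbenzene, CH2Cl2, 0 °C → rt
Reagents that add atoms: none
Why: Acidolysis of a para-methoxybenzyl aryl ether through the stabilised benzylic cation, trapped by pentamethylbenzene in a Friedel–Crafts alkylation; methyl ethers, lactones and both pyranone double bonds are inert to TFA, and hydrogenolysis is avoided.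

## Compound list

1 | sesamol (1,3-benzodioxol-5-ol) | Oc1ccc2OCOc2c1 | starting material
2 | 6-bromo-1,3-benzodioxol-5-ol | Oc1cc2OCOc2cc1Br | intermediate
3 | [(6-bromo-1,3-benzodioxol-5-yl)oxy]trimethylsilane (formed in the flask, not isolated) | C[Si](C)(C)Oc1cc2OCOc2cc1Br | intermediate
4 | [6-(trimethylsilyloxy)-1,3-benzodioxol-5-yl]lithium (formed in the flask, not isolated) | [Li]c1cc2OCOc2cc1O[Si](C)(C)C | intermediate
5 | lithium 6-(trimethylsilyl)-1,3-benzodioxol-5-olate (formed in the flask, not isolated) | [Li+].[O-]c1cc2OCOc2cc1[Si](C)(C)C | intermediate
6 | 6-(trimethylsilyl)-1,3-benzodioxol-5-yl trifluoromethanesulfonate | C[Si](C)(C)c1cc2OCOc2cc1OS(=O)(=O)C(F)(F)F | intermediate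
7 | scopoletin (7-hydroxy-6-methoxy-2H-chromen-2-one) | COc1cc2ccc(=O)oc2cc1O | starting material
8 | ethyl bromoacetate | CCOC(=O)CBr | starting material
9 | ethyl 2-[(6-methoxy-2-oxo-2H-chromen-7-yl)oxy]acetate | CCOC(=O)COc1cc2oc(=O)ccc2cc1OC | intermediate
10 | N,N-dimethylformamide | CN(C)C=O | starting material
11 | lithium enolate of 9 (formed in the flask, not isolated) | [Li+].CCOC([O-])=COc1cc2oc(=O)ccc2cc1OC | intermediate
12 | chlorozinc enolate of 9 (formed in the flask, not isolated) | CCOC(O[Zn]Cl)=COc1cc2oc(=O)ccc2cc1OC | intermediate
13 | 4,5-methylenedioxybenzyne (5,6-didehydro-1,3-benzodioxole; formed in the flask, not isolated) | C1OC2=CC#CC=C2O1 | intermediate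
14 | 2-(dimethylamino)-4,5-methylenedioxy-2H-benzoxete (racemic; formed in the flask, not isolated) | CN(C)C1Oc2cc3OCOc3cc12 | intermediate
15 | 6-[(dimethylamino)methylidene]-3,4-methylenedioxycyclohexa-2,4-dien-1-one (formed in the flask, not isolated) | CN(C)C=C1C=C2OCOC2=CC1=O | intermediate
16 | chlorozinc phenoxide of ethyl 3-(dimethylamino)-3-(6-hydroxy-1,3-benzodioxol-5-yl)-2-[(6-methoxy-2-oxo-2H-chromen-7-yl)oxy]propanoate (racemic diastereomer mixture; formed in the flask, not isolated) | CCOC(=O)C(Oc1cc2oc(=O)ccc2cc1OC)C(N(C)C)c1cc2OCOc2cc1O[Zn]Cl | intermediate
17 | 4-(dimethylamino)-3-[(6-methoxy-2-oxo-2H-chromen-7-yl)oxy]-6,7-methylenedioxychroman-2-one (racemic diastereomer mixture; formed in the flask, not isolated) | CN(C)C1C(Oc2cc3oc(=O)ccc3cc2OC)C(=O)Oc2cc3OCOc3cc12 | intermediate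
18 | 3-[(6-methoxy-2-oxo-2H-chromen-7-yl)oxy]-6,7-methylenedioxycoumarin (7-[(6-methoxy-2-oxo-2H-chromen-7-yl)oxy]-6H-[1,3]dioxolo[4,5-g]chromen-6-one) | O=c1oc2cc3OCOc3cc2cc1Oc1cc2oc(=O)ccc2cc1OC | intermediate
19 | 6,7-dihydroxy-3-[(6-methoxy-2-oxo-2H-chromen-7-yl)oxy]-2H-chromen-2-one | O=c1oc2cc(O)c(O)cc2cc1Oc1cc2oc(=O)ccc2cc1OC | intermediate
20 | 6-hydroxy-7-[(4-methoxybenzyl)oxy]-3-[(6-methoxy-2-oxo-2H-chromen-7-yl)oxy]-2H-chromen-2-one | COc1ccc(COc2cc3oc(=O)c(Oc4cc5oc(=O)ccc5cc4OC)cc3cc2O)cc1 | intermediate
21 | 6-methoxy-7-[(4-methoxybenzyl)oxy]-3-[(6-methoxy-2-oxo-2H-chromen-7-yl)oxy]-2H-chromen-2-one | COc1ccc(COc2cc3oc(=O)c(Oc4cc5oc(=O)ccc5cc4OC)cc3cc2OC)cc1 | intermediate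
22 | 7-hydroxy-6-methoxy-3-[(6-methoxy-2-oxo-2H-chromen-7-yl)oxy]-2H-chromen-2-one | COc1cc2cc(Oc3cc4oc(=O)ccc4cc3OC)c(=O)oc2cc1O | target

## Step count and risks

Total: 8 steps. Longest linear sequence: 7 steps (steps 1, 2, 4, 5, 6, 7, 8 from sesamol **1**); the scopoletin branch (steps 3, 4, 5, 6, 7, 8) has 6.

**Step 4 (key step, proposed new method).** Most likely failures:
- capture of the aryne by the enolate carbon before DMF insertion (direct α-arylation);
- decay of the enolate at room temperature by self-condensation or conjugate addition to unit B;
- protonation of the enolate by moisture carried in with CsF;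
- incomplete loss of dimethylamine from **17**.

Fallback (known chemistry): setting out from **9**, saponification (NaOH, aqueous THF, then HCl; a lactone opened on the way recloses on acidification) should give 2-[(6-methoxy-2-oxo-2H-chromen-7-yl)oxy]acetic acid F1. Perkin condensation of F1 with commercial 2-hydroxy-4,5-methylenedioxybenzaldehyde (O=Cc1cc2OCOc2cc1O) in Ac2O with Et3N at about 120 °C, the classical route to 3-aryloxycoumarins, then forms C3–C4 and O1–C2 and comes back to the route at **18**.

**Step 5.** The lactone carbonyls may bind the boron reagent and stall the acetal opening, and forcing the reaction may start demethylation at C6'. Fallback: setting out from **18**, oxidation of the acetal CH2 with Pb(OAc)4 in hot benzene should give 7-[(6-methoxy-2-oxo-2H-chromen-7-yl)oxy]-6-oxo-6H-[1,3]dioxolo[4,5-g]chromen-2-yl acetate F2 (racemic). Mild aqueous acid then hydrolyses this orthoformate-type acetal and comes back to the route at **19**; no Lewis acid ever meets the methyl ethers.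

**Step 6.** Site selectivity between the two phenols may be poor, and double alkylation may occur if the second phenol is ionised. Fallback: setting out from **19**, both hydroxyls are methylated (MeI, K2CO3, DMF) to 6,7-dimethoxy-3-[(6-methoxy-2-oxo-2H-chromen-7-yl)oxy]-2H-chromen-2-one F3. The C7 methyl ether, the only one of the three whose phenoxide is conjugated with a lactone carbonyl, is then cleaved by nucleophilic demethylation (LiCl, DMF, about 140 °C). This uses the same acidity difference in the leaving-group sense, is less certain than the main sequence, and comes back to the route at **22**.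

## Further compounds

F1 | step 4 | 2-[(6-methoxy-2-oxo-2H-chromen-7-yl)oxy]acetic acid | OC(=O)COc1cc2oc(=O)ccc2cc1OC
F2 | step 5 | 7-[(6-methoxy-2-oxo-2H-chromen-7-yl)oxy]-6-oxo-6H-[1,3]dioxolo[4,5-g]chromen-2-yl acetate (racemic) | CC(=O)OC1Oc2cc3oc(=O)c(Oc4cc5oc(=O)ccc5cc4OC)cc3cc2O1
F3 | step 6 | 6,7-dimethoxy-3-[(6-methoxy-2-oxo-2H-chromen-7-yl)oxy]-2H-chromen-2-one | COc1cc2cc(Oc3cc4oc(=O)ccc4cc3OC)c(=O)oc2cc1OC
A1 | alternative 1 | 7-[(tert-butyldimethylsilyl)oxy]-6-methoxy-3-[(6-methoxy-2-oxo-2H-chromen-7-yl)oxy]-2H-chromen-2-one | COc1cc2cc(Oc3cc4oc(=O)ccc4cc3OC)c(=O)oc2cc1O[Si](C)(C)C(C)(C)C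
A2 | alternative 1 | 5-[(tert-butyldimethylsilyl)oxy]-2-ethenyl-4-methoxyphenyl 2-{[5-(acryloyloxy)-4-ethenyl-2-methoxyphenyl]oxy}prop-2-enoate | C=Cc1cc(OC)c(O[Si](C)(C)C(C)(C)C)cc1OC(=O)C(=C)Oc1cc(OC(=O)C=C)c(C=C)cc1OC
A3 | alternative 2 | methyl 3-(4-tert-butoxy-2-hydroxy-5-methoxyphenyl)-2-[(6-methoxy-2-oxo-2H-chromen-7-yl)oxy]propanoate (racemic) | COC(=O)C(Cc1cc(OC)c(OC(C)(C)C)cc1O)Oc1cc2oc(=O)ccc2cc1OC
A4 | alternative 2 | pentacarbonyl[(1-tert-butoxyethenyl)(methoxy)methylidene]chromium, (CO)5Cr=C(OMe)C(OtBu)=CH2 | COC(=[Cr])C(=C)OC(C)(C)C.[C-]#[O+].[C-]#[O+].[C-]#[O+].[C-]#[O+].[C-]#[O+]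
A5 | alternative 2 | methyl 2-[(6-methoxy-2-oxo-2H-chromen-7-yl)oxy]pent-4-ynoate (racemic) | COC(=O)C(CC#C)Oc1cc2oc(=O)ccc2cc1OC
A6 | alternative 3 | 7-[(7-acetoxy-6-methoxy-2-oxo-2H-chromen-3-yl)oxy]-6-methoxychroman-2-one | COc1cc2c(cc1Oc1cc3cc(OC)c(OC(C)=O)cc3oc1=O)OC(=O)CC2
A7 | alternative 3 | 6-[(7-acetoxy-6-methoxy-2-oxo-2H-chromen-3-yl)oxy]-5-methoxyindan-1-one | COc1cc2c(cc1Oc1cc3cc(OC)c(OC(C)=O)cc3oc1=O)C(=O)CC2
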